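**Plan**
1. Retrosynthesis: after removal of three MOM ethers, ring C is cut at O1–C8a and C4–C4a in one operation. This is possible because O1 and the C4 carbonyl sit on the adjacent ring-A carbons C8a and C4a, the two termini of an aryne, with the C5 oxygen next to C4a to steer the addition.
2. The two pieces are a fully substituted ring-A aryne (as its o-silylaryl triflate) and an (S)-β-silyloxy ester that carries ring B with its fused dimethylpyran.
3. Ring-A piece, from resorcinol: C6–prenyl, then the third oxygen (C–H borylation/oxidation), then C4a–Si and C8–prenyl by two carbamate-directed metalations run in one flask; the carbamate oxygen becomes the triflate.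
4. Ring-B piece, from resorcinol and 3-methylbut-2-enal: dimethylpyran annulation, then C1′–C2 by formylation and C2–C3 by an acetate aldol.
5. Forward ring order: the dimethylpyran ring first, ring C last in the aryne step; rings A and B are both bought as resorcinol.
6. Stereochemistry: C2, the only stereocentre, is set by asymmetric transfer hydrogenation of the β-keto ester and is carried through the annulation because its C–O bond is never broken.

Key step: step 14

Remark: the β-hydroxy ester enters the annulation as its trimethylsilyl ether, so that fluoride releases alkoxide and aryne together and no O–H proton is present to quench the aryl anion.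

**Route**

Step 1
Reactants: 1 resorcinol
Product: 2 1,3-bis(methoxymethoxy)benzene
Conditions: MOMCl, i-Pr2NEt, CH2Cl2, 0 °C → rt
Reagents that add atoms: chloromethyl methyl ether, COCCl
Why: Double O-alkylation of the phenols (Williamson-type MOM protection) installs the two groups that direct the next metalation.

Step 2
Reactants: 2 1,3-bis(methoxymethoxy)benzene; 3 prenyl bromide (1-bromo-3-methylbut-2-ene)
Product: 5 1,3-bis(methoxymethoxy)-2-(3-methylbut-2-en-1-yl)benzene, via aryllithium 4 (not isolated)
Conditions: n-BuLi, THF, 0 °C → rt; CuI (cat.), 3, −78 °C → rt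
Reagents that add atoms: none
Why: Directed ortho-metalation takes C2 between the two cooperating OMOM groups, and the aryllithium is alkylated at the primary carbon of the allylic bromide under copper catalysis (SN2).

Step 3
Reactants: 5 1,3-bis(methoxymethoxy)-2-(3-methylbut-2-en-1-yl)benzene
Product: 7 3,5-bis(methoxymethoxy)-4-(3-methylbut-2-en-1-yl)phenol, via arylboronate 6 (not isolated)
Conditions: [Ir(OMe)(cod)]2 (cat.), 4,4′-di-tert-butyl-2,2′-bipyridine, B2pin2, THF, 60 °C; then H2O2, aq NaOH, 0 °C
Reagents that add atoms: hydrogen peroxide, OO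
Why: Sterically controlled iridium-catalysed C–H borylation (Hartwig–Miyaura type) should take the only ring position without an ortho substituent, and oxidation of the C–B bond then gives the phenol.

Step 4
Reactants: 7 3,5-bis(methoxymethoxy)-4-(3-methylbut-2-en-1-yl)phenol
Product: 8 3,5-bis(methoxymethoxy)-4-(3-methylbut-2-en-1-yl)phenyl N-(propan-2-yl)carbamate
Conditions: i-PrNCO, Et3N (cat.), CH2Cl2, rt
Reagents that add atoms: isopropyl isocyanate, CC(C)N=C=O
Why: Base-catalysed addition of the phenol to the isocyanate (carbamoylation) gives the secondary carbamate that serves first as directing group and later as a cleavable handle.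

Step 5
Reactants: 8 3,5-bis(methoxymethoxy)-4-(3-methylbut-2-en-1-yl)phenyl N-(propan-2-yl)carbamate; 3 prenyl bromide
Product: 14 3,5-bis(methoxymethoxy)-4,6-bis(3-methylbut-2-en-1-yl)-2-(trimethylsilyl)phenyl N-(propan-2-yl)carbamate, via N-silyl carbamate 9 (not isolated), via ortho-lithiated carbamate 10 (not isolated), via N-silyl arylsilane 11 (not isolated), via aryllithium 12 (not isolated), via N-silyl diprenyl carbamate 13 (not isolated)
Conditions: TBSOTf, TMEDA, Et2O, 0 °C → rt; n-BuLi, TMEDA, −78 °C; TMSCl, −78 °C → rt; volatiles removed in vacuo under argon, fresh Et2O; n-BuLi, TMEDA, −78 °C; CuBr·SMe2, then 3, −78 → 0 °C; cold aq NaHSO4 work-up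
Reagents that add atoms: chlorotrimethylsilane, C[Si](C)(C)Cl
Why: Sequential directed ortho-metalation of the in situ N-silylated carbamate first takes one of the two equivalent positions between carbamate and OMOM, which the chlorosilane quench silylates, and, once the volatile excess chlorosilane has been stripped, takes the one remaining ring hydrogen (again between carbamate and OMOM), where transmetalation to copper and SN2 attack on the allylic bromide set the second prenyl group; the N–Si bond is made once, serves both metalations and is hydrolysed only in the final work-up, and silylating first keeps a benzylic C–H away from the carbamate until the last C–C bond is made.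

Step 6
Reactants: 14 3,5-bis(methoxymethoxy)-4,6-bis(3-methylbut-2-en-1-yl)-2-(trimethylsilyl)phenyl N-(propan-2-yl)carbamate
Product: 16 3,5-bis(methoxymethoxy)-4,6-bis(3-methylbut-2-en-1-yl)-2-(trimethylsilyl)phenyl trifluoromethanesulfonate, via silylphenol 15 (not isolated)
Conditions: DBU, Et2NH, MeCN, 40 °C; then PhNTf2, rt
Reagents that add atoms: N-phenylbis(trifluoromethanesulfonimide), O=S(=O)(N(c1ccccc1)S(=O)(=O)C(F)(F)F)C(F)(F)F
Why: E1cB cleavage of the secondary carbamate (the isocyanate is trapped by the amine) frees the hindered phenoxide, which is O-sulfonylated by the triflimide to give the o-silylaryl triflate aryne precursor.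

Step 7
Reactants: 1 resorcinol; 17 3-methylbut-2-enal
Product: 18 2,2-dimethyl-2H-chromen-7-ol
Conditions: pyridine, 140 °C (sealed tube), 1 in excess
Reagents that add atoms: none
Why: Condensation of the enal at C4 of resorcinol gives an ortho-quinone methide that closes by oxa-6π electrocyclisation (formal [3+3] chromene annulation), with excess resorcinol limiting double annulation.

Step 8
Reactants: 18 2,2-dimethyl-2H-chromen-7-ol
Product: 19 7-hydroxy-2,2-dimethyl-2H-chromene-6-carbaldehyde
Conditions: MgCl2, Et3N, (CH2O)n, MeCN, reflux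
Reagents that add atoms: paraformaldehyde (formaldehyde unit), C=O
Why: Magnesium phenoxide-directed ortho-formylation (Casnati–Skattebøl) should take the less hindered ortho position C6, para to the ring oxygen, and not C8 between the two oxygens.

Step 9
Reactants: 19 7-hydroxy-2,2-dimethyl-2H-chromene-6-carbaldehyde
Product: 20 7-(methoxymethoxy)-2,2-dimethyl-2H-chromene-6-carbaldehyde
Conditions: MOMCl, i-Pr2NEt, CH2Cl2, 0 °C → rt
Reagents that add atoms: chloromethyl methyl ether, COCCl
Why: O-alkylation of the chelated phenol with the chloromethyl ether (MOM protection).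

Step 10
Reactants: 20 7-(methoxymethoxy)-2,2-dimethyl-2H-chromene-6-carbaldehyde; 21 methyl acetate
Product: 23 methyl (3RS)-3-hydroxy-3-[7-(methoxymethoxy)-2,2-dimethyl-2H-chromen-6-yl]propanoate, via lithium ester enolate 22 (not isolated)
Conditions: LDA (commercial solution), THF, −78 °C; then 20, −78 °C; aq NH4Cl
Reagents that add atoms: none
Why: Aldol addition of the ester lithium enolate to the non-enolisable aldehyde at low temperature; the racemic carbinol is corrected by the oxidation–reduction pair that follows.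

Step 11
Reactants: 23 methyl (3RS)-3-hydroxy-3-[7-(methoxymethoxy)-2,2-dimethyl-2H-chromen-6-yl]propanoate
Product: 24 methyl 3-[7-(methoxymethoxy)-2,2-dimethyl-2H-chromen-6-yl]-3-oxopropanoate
Conditions: Dess–Martin periodinane, NaHCO3, CH2Cl2, 0 °C → rt
Reagents that add atoms: none
Why: Dess–Martin oxidation of the secondary benzylic alcohol to the β-keto ester under buffered conditions that spare the MOM ether and the chromene.

Step 12
Reactants: 24 methyl 3-[7-(methoxymethoxy)-2,2-dimethyl-2H-chromen-6-yl]-3-oxopropanoate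
Product: 25 methyl (3S)-3-hydroxy-3-[7-(methoxymethoxy)-2,2-dimethyl-2H-chromen-6-yl]propanoate
Conditions: RuCl(p-cymene)[(S,S)-TsDPEN] (cat.), HCO2H/Et3N (1:1), DMF, 40 °C
Reagents that add atoms: none
Why: Noyori asymmetric transfer hydrogenation of the aryl ketone, in which the (S,S)-ligand directs hydride to the face that gives the (S)-carbinol through the usual CH/π contact between the η6-arene and the substrate aryl group, the alkenes being untouched.

Step 13
Reactants: 25 methyl (3S)-3-hydroxy-3-[7-(methoxymethoxy)-2,2-dimethyl-2H-chromen-6-yl]propanoate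
Product: 26 methyl (3S)-3-[7-(methoxymethoxy)-2,2-dimethyl-2H-chromen-6-yl]-3-[(trimethylsilyl)oxy]propanoate
Conditions: TMSCl, imidazole, CH2Cl2, 0 °C
Reagents that add atoms: chlorotrimethylsilane, C[Si](C)(C)Cl
Why: Silyl ether formation masks the alkoxide as a fluoride-labile group and protects the aldol from retro-aldol cleavage until the annulation.

Step 14
Reactants: 16 3,5-bis(methoxymethoxy)-4,6-bis(3-methylbut-2-en-1-yl)-2-(trimethylsilyl)phenyl trifluoromethanesulfonate; 26 methyl (3S)-3-[7-(methoxymethoxy)-2,2-dimethyl-2H-chromen-6-yl]-3-[(trimethylsilyl)oxy]propanoate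
Product: 30 (2S)-5,7-bis(methoxymethoxy)-2-[7-(methoxymethoxy)-2,2-dimethyl-2H-chromen-6-yl]-6,8-bis(3-methylbut-2-en-1-yl)-2,3-dihydro-4H-chromen-4-one, via aryne 27 (not isolated), via cesium alkoxide 28 (not isolated), via aryl anion 29 (not isolated)
Conditions: 16 (1.3 equiv), CsF, 18-crown-6, THF, 4 Å molecular sieves, 0 °C → rt; pH 7 buffer quench
Reagents that add atoms: none
Why: Proposed new method: fluoride removes the C-silyl group of 16 to give aryne 27 (loss of triflate) and the O-silyl group of 26 to give alkoxide 28 in a proton-free medium; 28 adds to C8a of 27 (O1–C8a) and the resulting C4a aryl anion 29 attacks the ester carbonyl and expels methoxide (C4–C4a). The closest known reaction types are the fluoride-induced annulation of arynes with salicylate esters to xanthones and the O–H insertion of aliphatic alcohols into arynes; an aliphatic β-oxy ester and a tetrasubstituted aryne have not been combined in this way. Ring C (O1, C2, C3, C4, C4a, C8a) closes by a 6-exo-trig acyl substitution of the aryl anion on the ester. No stereocentre is formed, and C2 is carried over from 26 with retention because its C–O bond is never broken. The step needs attack of the alkoxide at C8a and not at C4a; the C5 OMOM group next to C4a polarises the aryne towards a more electrophilic C8a and stabilises the developing anion at C4a inductively, which should outweigh the steric cost of the C8 prenyl group. Low temperature, the absence of protons and re-silylation of free alkoxide by 16 or by fluorotrimethylsilane are meant to hold back retro-aldol cleavage and base-induced opening of the flavanone.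

Step 15
Reactants: 30 (2S)-5,7-bis(methoxymethoxy)-2-[7-(methoxymethoxy)-2,2-dimethyl-2H-chromen-6-yl]-6,8-bis(3-methylbut-2-en-1-yl)-2,3-dihydro-4H-chromen-4-one
Product: 31 euchrenone a3, (2S)-5,7-dihydroxy-2-(7-hydroxy-2,2-dimethyl-2H-chromen-6-yl)-6,8-bis(3-methylbut-2-en-1-yl)-2,3-dihydro-4H-chromen-4-one
Conditions: HCl (3 M aq), MeOH, 40 °C, stopped at full conversion
Reagents that add atoms: none
Why: Acid-catalysed acetal exchange with methanol removes the three MOM ethers (the C5 ether peri to the carbonyl fastest) under conditions mild enough that the prenyl groups, the chromene and C2 should remain untouched.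

**Compound list**
1 | resorcinol | Oc1cccc(O)c1 | starting material
2 | 1,3-bis(methoxymethoxy)benzene | COCOc1cccc(OCOC)c1 | intermediate
3 | prenyl bromide (1-bromo-3-methylbut-2-ene) | CC(C)=CCBr | starting material
4 | [2,6-bis(methoxymethoxy)phenyl]lithium (formed in situ) | [Li]c1c(OCOC)cccc1OCOC | intermediate
5 | 1,3-bis(methoxymethoxy)-2-(3-methylbut-2-en-1-yl)benzene | COCOc1cccc(OCOC)c1CC=C(C)C | intermediate
6 | 2-[3,5-bis(methoxymethoxy)-4-(3-methylbut-2-en-1-yl)phenyl]-4,4,5,5-tetramethyl-1,3,2-dioxaborolane (formed in situ) | COCOc1cc(B2OC(C)(C)C(C)(C)O2)cc(OCOC)c1CC=C(C)C | intermediate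
7 | 3,5-bis(methoxymethoxy)-4-(3-methylbut-2-en-1-yl)phenol | COCOc1cc(O)cc(OCOC)c1CC=C(C)C | intermediate
8 | 3,5-bis(methoxymethoxy)-4-(3-methylbut-2-en-1-yl)phenyl N-(propan-2-yl)carbamate | CC(C)NC(=O)Oc1cc(OCOC)c(CC=C(C)C)c(OCOC)c1 | intermediate
9 | N-(tert-butyldimethylsilyl) derivative of 8 (formed in situ) | CC(C)N(C(=O)Oc1cc(OCOC)c(CC=C(C)C)c(OCOC)c1)[Si](C)(C)C(C)(C)C | intermediate
10 | 2-lithio derivative of 9 (formed in situ) | CC(C)N(C(=O)Oc1cc(OCOC)c(CC=C(C)C)c(OCOC)c1[Li])[Si](C)(C)C(C)(C)C | intermediate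
11 | 3,5-bis(methoxymethoxy)-4-(3-methylbut-2-en-1-yl)-2-(trimethylsilyl)phenyl N-(tert-butyldimethylsilyl)-N-(propan-2-yl)carbamate (formed in situ) | CC(C)N(C(=O)Oc1cc(OCOC)c(CC=C(C)C)c(OCOC)c1[Si](C)(C)C)[Si](C)(C)C(C)(C)C | intermediate
12 | 6-lithio derivative of 11 (formed in situ) | CC(C)N(C(=O)Oc1c([Li])c(OCOC)c(CC=C(C)C)c(OCOC)c1[Si](C)(C)C)[Si](C)(C)C(C)(C)C | intermediate
13 | N-(tert-butyldimethylsilyl) derivative of 14 (formed in situ) | CC(C)N(C(=O)Oc1c(CC=C(C)C)c(OCOC)c(CC=C(C)C)c(OCOC)c1[Si](C)(C)C)[Si](C)(C)C(C)(C)C | intermediate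
14 | 3,5-bis(methoxymethoxy)-4,6-bis(3-methylbut-2-en-1-yl)-2-(trimethylsilyl)phenyl N-(propan-2-yl)carbamate | CC(C)NC(=O)Oc1c(CC=C(C)C)c(OCOC)c(CC=C(C)C)c(OCOC)c1[Si](C)(C)C | intermediate
15 | 3,5-bis(methoxymethoxy)-4,6-bis(3-methylbut-2-en-1-yl)-2-(trimethylsilyl)phenol (formed in situ) | CC(C)=CCc1c(O)c([Si](C)(C)C)c(OCOC)c(CC=C(C)C)c1OCOC | intermediate
16 | 3,5-bis(methoxymethoxy)-4,6-bis(3-methylbut-2-en-1-yl)-2-(trimethylsilyl)phenyl trifluoromethanesulfonate | CC(C)=CCc1c(OCOC)c(CC=C(C)C)c(OS(=O)(=O)C(F)(F)F)c([Si](C)(C)C)c1OCOC | intermediate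
17 | 3-methylbut-2-enal | CC(C)=CC=O | starting material
18 | 2,2-dimethyl-2H-chromen-7-ol | CC1(C)C=Cc2ccc(O)cc2O1 | intermediate
19 | 7-hydroxy-2,2-dimethyl-2H-chromene-6-carbaldehyde | CC1(C)C=Cc2cc(C=O)c(O)cc2O1 | intermediate
20 | 7-(methoxymethoxy)-2,2-dimethyl-2H-chromene-6-carbaldehyde | CC1(C)C=Cc2cc(C=O)c(OCOC)cc2O1 | intermediate
21 | methyl acetate | COC(C)=O | starting material
22 | lithium 1-methoxyethen-1-olate (formed in situ) | [Li]OC(=C)OC | intermediate
23 | methyl (3RS)-3-hydroxy-3-[7-(methoxymethoxy)-2,2-dimethyl-2H-chromen-6-yl]propanoate | COC(=O)CC(O)c1cc2c(cc1OCOC)OC(C)(C)C=C2 | intermediate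
24 | methyl 3-[7-(methoxymethoxy)-2,2-dimethyl-2H-chromen-6-yl]-3-oxopropanoate | COC(=O)CC(=O)c1cc2c(cc1OCOC)OC(C)(C)C=C2 | intermediate
25 | methyl (3S)-3-hydroxy-3-[7-(methoxymethoxy)-2,2-dimethyl-2H-chromen-6-yl]propanoate | COC(=O)C[C@@H](c1cc2c(cc1OCOC)OC(C)(C)C=C2)O | intermediate
26 | methyl (3S)-3-[7-(methoxymethoxy)-2,2-dimethyl-2H-chromen-6-yl]-3-[(trimethylsilyl)oxy]propanoate | COC(=O)C[C@@H](c1cc2c(cc1OCOC)OC(C)(C)C=C2)O[Si](C)(C)C | intermediate
27 | 1,2-didehydro-3,5-bis(methoxymethoxy)-4,6-bis(3-methylbut-2-en-1-yl)benzene, the C4a–C8a aryne (formed in situ) | CC(C)=CCC1=C(OCOC)C#CC(CC=C(C)C)=C1OCOC | intermediate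
28 | cesium (1S)-3-methoxy-1-[7-(methoxymethoxy)-2,2-dimethyl-2H-chromen-6-yl]-3-oxopropan-1-olate (formed in situ) | COC(=O)C[C@@H](c1cc2c(cc1OCOC)OC(C)(C)C=C2)[O-].[Cs+] | intermediate
29 | cesium salt of the C4a aryl anion of the (S)-O-aryl ether of 25 (formed in situ) | COC(=O)C[C@@H](c1cc2c(cc1OCOC)OC(C)(C)C=C2)Oc1c(CC=C(C)C)c(OCOC)c(CC=C(C)C)c(OCOC)[c-]1.[Cs+] | intermediate
30 | (2S)-5,7-bis(methoxymethoxy)-2-[7-(methoxymethoxy)-2,2-dimethyl-2H-chromen-6-yl]-6,8-bis(3-methylbut-2-en-1-yl)-2,3-dihydro-4H-chromen-4-one | CC(C)=CCc1c(OCOC)c(CC=C(C)C)c2c(c1OCOC)C(=O)C[C@@H](c1cc3c(cc1OCOC)OC(C)(C)C=C3)O2 | intermediate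
31 | euchrenone a3 | CC(C)=CCc1c(O)c(CC=C(C)C)c2c(c1O)C(=O)C[C@@H](c1cc3c(cc1O)OC(C)(C)C=C3)O2 | target

**Step count and risks**
Total: 15 steps. Longest linear sequence: 9 steps (steps 7–13, 14, 15); the ring-A branch (steps 1–6, 14, 15) has 8.

Step 14 (annulation). What may go wrong: quenching of the aryl anion by stray protons before it acylates, addition of the alkoxide to the wrong aryne terminus next to the OMOM group, or erosion of the C2 configuration through retro-aldol cleavage of the alkoxide or base-induced opening of the flavanone to the chalcone. The fallback uses known chemistry, sets out from 20 and 16 and comes back at 30. Knoevenagel–Doebner condensation of 20 with malonic acid (pyridine, piperidine, 90 °C) proceeds through the arylidenemalonic acid F1 and gives the (E)-acrylic acid F2. Fluoride-induced C–O addition of the carboxylic acid F2 to the aryne from 16 (CsF, THF, heating), followed by acyl migration, gives the 2′-hydroxychalcone F3, which under the same basic conditions closes by oxa-Michael addition to the racemic flavanone F4. Kinetic resolution of F4 by asymmetric transfer hydrogenation with RuCl(p-cymene)[(R,R)-TsDPEN] and HCO2H/Et3N should reduce the (2R)-ketone to the cis-(2R,4R)-flavan-4-ol F5 and leave (2S)-30.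

Step 5 (silylation and second prenylation in one flask). What may go wrong: capture of the second aryllithium by chlorosilane that was not fully stripped, loss of the N-silyl group between the two metalations followed by fragmentation of the carbamate, incomplete lithiation at the crowded position between the N-silyl carbamate and the OMOM group, or SN2′ attack on the allylic bromide giving the reverse-prenyl isomer. The fallback sets out from 8 and comes back at 14. The two metalations are run as separate operations and the prenyl group is built from an allyl group. The first metalation (9, 10, 11; TMSCl quench, cold aq NaHSO4 work-up) is stopped at the mono-silylated carbamate F6, 3,5-bis(methoxymethoxy)-4-(3-methylbut-2-en-1-yl)-2-(trimethylsilyl)phenyl N-(propan-2-yl)carbamate, which is purified. Renewed N-silylation of F6 (TBSOTf, TMEDA) returns 11, lithiation gives 12, and the arylcopper (CuBr·SMe2) is trapped with allyl bromide, for which both modes of attack give the same product. This gives the N-silyl allylarene F7 and, after work-up, the allyl carbamate F8. Olefin cross-metathesis of F8 with 2-methylbut-2-ene (second-generation Grubbs catalyst RuCl2(=CHPh)(H2IMes)(PCy3), CH2Cl2, 40 °C) then turns the allyl into the prenyl group of 14.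

Step 3 (C–H borylation/oxidation). What may go wrong: hydroboration or isomerisation of the prenyl double bond by the iridium boryl species and pinacolborane during C–H borylation. The fallback sets out from 2 and comes back at 7. Borylation/oxidation is run on 2 before any alkene is present, giving the arylboronate F9 and then 3,5-bis(methoxymethoxy)phenol F10. F10 is silylated (TIPSCl, imidazole) to the triisopropylsilyl ether F11, which is lithiated between the two OMOM groups (n-BuLi, THF) to the aryllithium F12 and alkylated with 3 (CuI cat.) to the prenylated silyl ether F13. TBAF then frees phenol 7.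

Further compounds
F1 | step 14 | 2-{[7-(methoxymethoxy)-2,2-dimethyl-2H-chromen-6-yl]methylidene}propanedioic acid | COCOc1cc2OC(C)(C)C=Cc2cc1C=C(C(O)=O)C(O)=O
F2 | step 14 | (2E)-3-[7-(methoxymethoxy)-2,2-dimethyl-2H-chromen-6-yl]prop-2-enoic acid | COCOc1cc2OC(C)(C)C=Cc2cc1/C=C/C(O)=O
F3 | step 14 | (2E)-1-[2-hydroxy-4,6-bis(methoxymethoxy)-3,5-bis(3-methylbut-2-en-1-yl)phenyl]-3-[7-(methoxymethoxy)-2,2-dimethyl-2H-chromen-6-yl]prop-2-en-1-one | CC(C)=CCc1c(O)c(C(=O)/C=C/c2cc3C=CC(C)(C)Oc3cc2OCOC)c(OCOC)c(CC=C(C)C)c1OCOC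
F4 | step 14 | (2RS)-5,7-bis(methoxymethoxy)-2-[7-(methoxymethoxy)-2,2-dimethyl-2H-chromen-6-yl]-6,8-bis(3-methylbut-2-en-1-yl)-2,3-dihydro-4H-chromen-4-one | CC(C)=CCc1c(OCOC)c(CC=C(C)C)c2c(c1OCOC)C(=O)CC(c1cc3c(cc1OCOC)OC(C)(C)C=C3)O2
F5 | step 14 | (2R,4R)-5,7-bis(methoxymethoxy)-2-[7-(methoxymethoxy)-2,2-dimethyl-2H-chromen-6-yl]-6,8-bis(3-methylbut-2-en-1-yl)-3,4-dihydro-2H-chromen-4-ol | CC(C)=CCc1c(OCOC)c(CC=C(C)C)c2c(c1OCOC)[C@H](O)C[C@H](c1cc3c(cc1OCOC)OC(C)(C)C=C3)O2
F6 | step 5 | 3,5-bis(methoxymethoxy)-4-(3-methylbut-2-en-1-yl)-2-(trimethylsilyl)phenyl N-(propan-2-yl)carbamate | CC(C)NC(=O)Oc1cc(OCOC)c(CC=C(C)C)c(OCOC)c1[Si](C)(C)C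
F7 | step 5 | 3,5-bis(methoxymethoxy)-4-(3-methylbut-2-en-1-yl)-6-(prop-2-en-1-yl)-2-(trimethylsilyl)phenyl N-(tert-butyldimethylsilyl)-N-(propan-2-yl)carbamate | C=CCc1c(OC(=O)N(C(C)C)[Si](C)(C)C(C)(C)C)c([Si](C)(C)C)c(OCOC)c(CC=C(C)C)c1OCOC
F8 | step 5 | 3,5-bis(methoxymethoxy)-4-(3-methylbut-2-en-1-yl)-6-(prop-2-en-1-yl)-2-(trimethylsilyl)phenyl N-(propan-2-yl)carbamate | C=CCc1c(OC(=O)NC(C)C)c([Si](C)(C)C)c(OCOC)c(CC=C(C)C)c1OCOC
F9 | step 3 | 2-[3,5-bis(methoxymethoxy)phenyl]-4,4,5,5-tetramethyl-1,3,2-dioxaborolane | COCOc1cc(OCOC)cc(B2OC(C)(C)C(C)(C)O2)c1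
F10 | step 3 | 3,5-bis(methoxymethoxy)phenol | COCOc1cc(O)cc(OCOC)c1
F11 | step 3 | [3,5-bis(methoxymethoxy)phenoxy]tri(propan-2-yl)silane | COCOc1cc(OCOC)cc(O[Si](C(C)C)(C(C)C)C(C)C)c1
F12 | step 3 | {2,6-bis(methoxymethoxy)-4-[tri(propan-2-yl)silyloxy]phenyl}lithium | [Li]c1c(OCOC)cc(O[Si](C(C)C)(C(C)C)C(C)C)cc1OCOC
F13 | step 3 | [3,5-bis(methoxymethoxy)-4-(3-methylbut-2-en-1-yl)phenoxy]tri(propan-2-yl)silane | COCOc1cc(O[Si](C(C)C)(C(C)C)C(C)C)cc(OCOC)c1CC=C(C)C
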